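**One step.** I began from a one-step world, Q and D giving E and stopping there, where E climbs and stays.

| flask | Q | D | remark | time |
|---|---|---|---|---|
| south-west | 0.20 M | 1.5 equiv (fed, over 40 min) | run made earlier; the fed solution adds 0.10 times the starting volume |  |
| east | 0.45 M | 1.5 equiv (fed, over 40 min) | run made earlier; the fed solution adds 0.10 times the starting volume |  |
| north-east | 0.30 M | 0.75 equiv (fed, over 40 min) | run made earlier; the fed solution adds 0.10 times the starting volume |  |
| flask | 0.30 M | 1.50 equiv (fed, over 40 min) | the fed solution adds 0.10 times the starting volume | 6.0 h |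

| run | time / h | E / % |
|---|---|---|
| south-west | 0.250 | 8.1 |
| south-west | 0.417 | 15.0 |
| south-west | 0.667 | 28.0 |
| south-west | 1.00 | 36.5 |
| south-west | 2.00 | 31.6 |
| south-west | 3.00 | 28.6 |
| south-west | 5.00 | 20.4 |
| east | 0.250 | 13.3 |
| east | 0.417 | 23.0 |
| east | 0.667 | 32.2 |
| east | 1.00 | 32.4 |
| east | 2.00 | 20.5 |
| east | 3.00 | 19.0 |
| east | 5.00 | 11.3 |
| north-east | 0.250 | 4.5 |
| north-east | 0.500 | 15.5 |
| north-east | 1.00 | 23.0 |
| north-east | 2.50 | 16.9 |
| north-east | 5.00 | 10.2 |

(readings scatter by 1 percentage point)

- time up to 6.0 h at which E stands highest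
- the amount of E, in percent of the Q charged, at that time

- every charge counts on the volume at the start, and the solution that is fed holds the whole dose

**Odd pair.** With equal equivalents, the east run led the south-west run at 0.250 h, 13.3% against 8.1%, yet trailed at 5.00 h, 11.3% against 20.4%.

**Counting turnovers.** Hours misled me here. With 2.25 times the charge, the east run stood at 20.5% after 2.00 h, and the south-west run reached 20.4% after 2.50 times those hours. From 1.00 h to 5.00 h, E fell at 0.145 h⁻¹ in the south-west run and 0.263 h⁻¹ in the east run. I divided each by its charge, averaged, and scaled to this flask: 0.197 h⁻¹, the loss rate, a rough average over those hours, read from scattered readings, and not a constant. Multiplied by hours, it counts turnovers of loss.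

**My reckoning.** The feed gives 0.0875 turnovers in the south-west run, 0.197 in the east run and 0.131 in this flask. Placing this flask between the two readings at 1.00 h by charge gave me 34.9%, soon after the feed ended.

**The result.** The forecast, 35.5% at 0.95 h, stood above mine and held that “The peak comes shortly after the feed ends”. The flask gave 34.8% at 0.909 h.

    Q + E → X (k = 0.0409 M⁻¹ min⁻¹)
    Q + D ⇌ E + J (K = 0.322, k = 0.0951 M⁻¹ min⁻¹)

**Two paces.** At 6.00 h in this flask, Q + D and E + J relaxed with a half-life of 0.142 h. Q by the step to X then had a half-life of 7.1 h, much slower.

**Thin neighbour.** With 0.075 M of Q, the loss rate scales to 0.0492 h⁻¹, so the hours from the feed's end to 6.0 h hold 0.262 turnovers, taking the south-west peak reading down to 28.1%. That flask computed a best of 36.2% and ended at 29.8%.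

The runs were computed on assumed constants; scatter was added.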